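**Strategy.** Ring C is cut so that C3–C4 arrive as a ketene. C2, which carries O1 and ring B, is treated as the α-carbon of an O-aryl mandelic acid, made enantiopure by transfer hydrogenation and Mitsunobu inversion. In the key step the derived diazoketone undergoes a photochemical Wolff rearrangement, in which C2 migrates with retention to the diazo carbon (C2–C3), and the resulting ketene acylates C4a of ring A, the carbon ortho to O1 and C5–O and para to C7–O (C4–C4a). The precursor is an acyclic 1-aryloxy-1-aryl-3-diazopropan-2-one with bromine at the future C8. The hydrated lavandulyl chain, made by auxiliary-controlled dienolate alkylation, is then coupled there by Negishi reaction.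

Key step: step 15

Abbreviations: TBS = tert-butyldimethylsilyl, TES = triethylsilyl, TBSO/TESO = the corresponding silyloxy groups.

Assumption: the (R,R)-TsDPEN ruthenium catalyst is taken to give the (S)-hydroxy ester 17, as the aryl-ketone model predicts; should the sense prove opposite, the (S,S) catalyst is used and nothing else changes.

**Route**

Step 1
Reactants: 1 (S)-4-benzyloxazolidin-2-one; 2 3-methylbut-2-enoyl chloride
Product: 4 (4S)-4-benzyl-3-(3-methylbut-2-enoyl)oxazolidin-2-one, via N-lithio oxazolidinone 3 (not isolated)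
Conditions: n-BuLi, THF, –78 °C; then 2, –78 → 0 °C
Reagents that add atoms: none
Why: N-acylation of the lithiated Evans auxiliary by the acid chloride is fast at –78 °C and leaves the conjugated double bond in place.

Step 2
Reactants: 4 (4S)-4-benzyl-3-(3-methylbut-2-enoyl)oxazolidin-2-one; 5 1-bromo-3-methylbut-2-ene (prenyl bromide)
Product: 7 (4S)-4-benzyl-3-[(2S)-5-methyl-2-(prop-1-en-2-yl)hex-4-enoyl]oxazolidin-2-one, via sodium dienolate 6 (not isolated)
Conditions: NaN(SiMe3)2, THF, –78 °C; then 5, –78 → –40 °C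
Reagents that add atoms: none
Why: γ-deprotonation gives the chelated Z(O)-dienolate, which is alkylated at the α-carbon (deconjugative Evans alkylation) on the face remote from the benzyl group, so that the new stereocentre should be (S) and the isopropenyl group is unveiled.

Step 3
Reactants: 7 (4S)-4-benzyl-3-[(2S)-5-methyl-2-(prop-1-en-2-yl)hex-4-enoyl]oxazolidin-2-one
Product: 8 (4S)-4-benzyl-3-[(2S)-3-(3,3-dimethyloxiran-2-yl)-2-(prop-1-en-2-yl)propanoyl]oxazolidin-2-one (both epimers at the oxirane carbon)
Conditions: mCPBA (1.05 equiv), NaHCO3, CH2Cl2, 0 °C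
Reagents that add atoms: mCPBA, O=C(OO)c1cccc(Cl)c1
Why: Prilezhaev epoxidation should take the electron-rich trisubstituted alkene in preference to the 1,1-disubstituted alkene next to the imide-bearing carbon; the new oxirane centre is erased in step 4.

Step 4
Reactants: 8 (4S)-4-benzyl-3-[(2S)-3-(3,3-dimethyloxiran-2-yl)-2-(prop-1-en-2-yl)propanoyl]oxazolidin-2-one
Product: 9 (2S)-5-methyl-2-(prop-1-en-2-yl)hexane-1,5-diol
Conditions: LiAlH4, THF, 0 °C → rt
Reagents that add atoms: none
Why: hydride cleaves the imide to the primary alcohol and opens the oxirane by SN2 attack at its less substituted carbon, which gives the tertiary alcohol and leaves the α-stereocentre untouched.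

Step 5
Reactants: 9 (2S)-5-methyl-2-(prop-1-en-2-yl)hexane-1,5-diol
Product: 10 (5S)-6-iodo-2-methyl-5-(prop-1-en-2-yl)hexan-2-ol
Conditions: PPh3, I2, imidazole, CH2Cl2, 0 °C
Reagents that add atoms: iodine, II
Why: Appel-type iodination proceeds by SN2 displacement and therefore takes the primary alcohol only, the tertiary one being unable to react in this way at 0 °C.

Step 6
Reactants: 10 (5S)-6-iodo-2-methyl-5-(prop-1-en-2-yl)hexan-2-ol
Product: 11 triethyl{[(5S)-6-iodo-2-methyl-5-(prop-1-en-2-yl)hexan-2-yl]oxy}silane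
Conditions: TESOTf, 2,6-lutidine, CH2Cl2, –78 °C
Reagents that add atoms: triethylsilyl triflate, CC[Si](CC)(CC)OS(=O)(=O)C(F)(F)F
Why: the silyl triflate silylates even the hindered tertiary alcohol, which has to be masked before the organozinc reagent is made.

Step 7
Reactants: 12 4-bromo-3-methoxyphenol
Product: 13 (4-bromo-3-methoxyphenoxy)(tert-butyl)dimethylsilane
Conditions: TBSCl, imidazole, DMF, rt
Reagents that add atoms: tert-butyldimethylsilyl chloride, CC(C)(C)[Si](C)(C)Cl
Why: standard silylation of a phenol gives an ether that tolerates the organolithium step and is removed by fluoride at the end.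

Step 8
Reactants: 13 (4-bromo-3-methoxyphenoxy)(tert-butyl)dimethylsilane; 14 diallyl oxalate
Product: 16 allyl 2-[4-(TBSO)-2-methoxyphenyl]-2-oxoacetate, via aryllithium 15 (not isolated)
Conditions: n-BuLi, THF, –78 °C; then addition to 14 (3 equiv), THF, –78 °C; NH4Cl work-up
Reagents that add atoms: none
Why: bromine–lithium exchange gives the aryllithium, and its addition to the oxalate diester stops at the tetrahedral adduct at –78 °C, which should release the α-keto ester on work-up.

Step 9
Reactants: 16 allyl 2-[4-(TBSO)-2-methoxyphenyl]-2-oxoacetate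
Product: 17 allyl (2S)-2-hydroxy-2-[4-(TBSO)-2-methoxyphenyl]acetate
Conditions: RuCl(p-cymene)[(R,R)-TsDPEN] (1 mol %), HCO2H/Et3N (5:2), CH2Cl2, 0 °C → rt
Reagents that add atoms: none
Why: Noyori asymmetric transfer hydrogenation of the aryl glyoxylate, in which the chiral Ru–H/N–H catalyst differentiates the ketone faces and should set the (S)-carbinol.

Step 10
Reactants: 18 phloroglucinol
Product: 19 3,5-bis(TBSO)phenol
Conditions: TBSCl (2.0 equiv), imidazole, DMF, 0 °C
Reagents that add atoms: tert-butyldimethylsilyl chloride, CC(C)(C)[Si](C)(C)Cl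
Why: bis-silylation of three equivalent hydroxyls is statistical, and the mono- and tris-silylated fractions can be separated and recycled.

Step 11
Reactants: 19 3,5-bis(TBSO)phenol
Product: 20 2-bromo-3,5-bis(TBSO)phenol
Conditions: NBS (1.0 equiv), i-Pr2NH (10 mol %), CH2Cl2, –78 → 0 °C
Reagents that add atoms: N-bromosuccinimide, O=C1CCC(=O)N1Br
Why: amine-mediated ortho-bromination of the phenol should place bromine next to the free hydroxyl, since the other open carbon lies between two bulky silyloxy groups.

Step 12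
Reactants: 17 allyl (2S)-2-hydroxy-2-[4-(TBSO)-2-methoxyphenyl]acetate; 20 2-bromo-3,5-bis(TBSO)phenol
Product: 21 allyl (2R)-2-[2-bromo-3,5-bis(TBSO)phenoxy]-2-[4-(TBSO)-2-methoxyphenyl]acetate
Conditions: PPh3, DIAD, toluene, 0 °C → rt
Reagents that add atoms: none
Why: Mitsunobu etherification of the α-hydroxy ester by the acidic ortho-bromophenol proceeds by SN2 displacement with inversion, so that the (S)-carbinol should give the (R)-aryl ether that becomes C2.

Step 13
Reactants: 21 allyl (2R)-2-[2-bromo-3,5-bis(TBSO)phenoxy]-2-[4-(TBSO)-2-methoxyphenyl]acetate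
Product: 22 (2R)-2-[2-bromo-3,5-bis(TBSO)phenoxy]-2-[4-(TBSO)-2-methoxyphenyl]acetic acid
Conditions: Pd(PPh3)4 (5 mol %), morpholine, THF, 0 °C → rt
Reagents that add atoms: none
Why: Tsuji–Trost deallylation frees the acid under neutral conditions that spare the aryl silyl ethers and the epimerisable α-centre, while the hindered electron-rich aryl bromide should not add to the zerovalent palladium phosphine complex at room temperature.

Step 14
Reactants: 22 (2R)-2-[2-bromo-3,5-bis(TBSO)phenoxy]-2-[4-(TBSO)-2-methoxyphenyl]acetic acid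
Product: 24 (1R)-1-[2-bromo-3,5-bis(TBSO)phenoxy]-3-diazo-1-[4-(TBSO)-2-methoxyphenyl]propan-2-one, via mixed carbonic anhydride 23 (not isolated)
Conditions: i-BuOCOCl, N-methylmorpholine, THF, –20 °C; then CH2N2, Et2O, –20 → 0 °C
Reagents that add atoms: diazomethane, C=[N+]=[N-]
Why: acylation of diazomethane by the mixed anhydride (first stage of an Arndt–Eistert sequence) runs cold with a weak base, which should keep the α-stereocentre intact.

Step 15
Reactants: 24 (1R)-1-[2-bromo-3,5-bis(TBSO)phenoxy]-3-diazo-1-[4-(TBSO)-2-methoxyphenyl]propan-2-one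
Product: 26 (2S)-8-bromo-5,7-bis(TBSO)-2-[4-(TBSO)-2-methoxyphenyl]chroman-4-one, via aryloxy ketene 25 (not isolated)
Conditions: hν (450 nm LEDs), CH2Cl2 (0.005 M), –40 °C; then Sc(OTf)3 (10 mol %), –40 → 0 °C
Reagents that add atoms: none
Why: Proposed new method: irradiation of the s-Z diazoketone expels N2 while C2 shifts from the carbonyl carbon to the diazo carbon (Wolff rearrangement), which forms C2–C3 and gives ketene 25; Sc(OTf)3 then activates the ketene carbonyl, C4a of ring A (ortho to O1 and to the C5 silyloxy group, para to the C7 silyloxy group) attacks C4 to form C4–C4a, and proton transfer gives the ketone. The closest known reaction types are the Wolff step of the Arndt–Eistert homologation of α-chiral diazoketones and the Lewis-acid-mediated Friedel–Crafts acylation of arenes by ketenes; their union into a chromanone annulation of an α-aryloxy diazoketone is the untested part. Ring C closes by a 6-exo-dig attack of the arene on the sp carbon of the ketene, with the C=O π bond outside the new ring. No stereocentre is created: C2, fixed in step 12, is relayed because the 1,2-shift is suprafacial with retention at the migrating carbon and C2–H is never acidified. The step needs rearrangement to outrun carbene insertion chemistry (secured by metal-free photolysis), C-acylation to outrun ketene dimerisation and ionisation of the benzylic C2–O1 bond (high dilution, low temperature, a mild Lewis acid added only after N2 loss, no amine that could trigger E1cB loss of the aryloxide), and a single site of closure, which the bromine on the other ortho carbon (the future C8) secures.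

Step 16
Reactants: 26 (2S)-8-bromo-5,7-bis(TBSO)-2-[4-(TBSO)-2-methoxyphenyl]chroman-4-one; 11 triethyl{[(5S)-6-iodo-2-methyl-5-(prop-1-en-2-yl)hexan-2-yl]oxy}silane
Product: 28 (2S)-5,7-bis(TBSO)-2-[4-(TBSO)-2-methoxyphenyl]-8-[(2R)-5-methyl-2-(prop-1-en-2-yl)-5-(TESO)hexyl]chroman-4-one, via alkylzinc iodide 27 (not isolated)
Conditions: 11, Zn dust, LiCl, THF, 40 °C; then 26, Pd(OAc)2 (5 mol %), SPhos (10 mol %), THF, 50 °C
Reagents that add atoms: none
Why: Negishi coupling of the primary alkylzinc iodide with the hindered, electron-rich aryl bromide should proceed with a bulky biarylphosphine ligand under neutral conditions that tolerate the ketone and the silyl ethers, and the chain stereocentre, β to zinc, is not involved.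

Step 17
Reactants: 28 (2S)-5,7-bis(TBSO)-2-[4-(TBSO)-2-methoxyphenyl]-8-[(2R)-5-methyl-2-(prop-1-en-2-yl)-5-(TESO)hexyl]chroman-4-one
Product: 29 (2S)-5,7-dihydroxy-8-[(2R)-5-hydroxy-5-methyl-2-(prop-1-en-2-yl)hexyl]-2-(4-hydroxy-2-methoxyphenyl)chroman-4-one
Conditions: TBAF, AcOH (1:1, 6 equiv each), THF, 0 °C → rt
Reagents that add atoms: none
Why: fluoride should cleave the three aryl TBS ethers and the tertiary TES ether, while the acetic acid buffer suppresses base-induced retro-oxa-Michael opening of ring C, which would scramble C2, and spares the isopropenyl group and the tertiary alcohol.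

**Compound list**

1 | (S)-4-benzyloxazolidin-2-one | O=C1N[C@@H](Cc2ccccc2)CO1 | starting material
2 | 3-methylbut-2-enoyl chloride | CC(C)=CC(Cl)=O | starting material
3 | N-lithio (S)-4-benzyloxazolidin-2-one | [Li]N1[C@@H](Cc2ccccc2)COC1=O | intermediate (not isolated)
4 | (4S)-4-benzyl-3-(3-methylbut-2-enoyl)oxazolidin-2-one | CC(C)=CC(=O)N1[C@@H](Cc2ccccc2)COC1=O | intermediate
5 | 1-bromo-3-methylbut-2-ene | CC(C)=CCBr | starting material
6 | sodium Z(O)-dienolate of 4 | C=C(C)/C=C(\[O-])N1[C@@H](Cc2ccccc2)COC1=O.[Na+] | intermediate (not isolated)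
7 | (4S)-4-benzyl-3-[(2S)-5-methyl-2-(prop-1-en-2-yl)hex-4-enoyl]oxazolidin-2-one | C=C(C)[C@H](CC=C(C)C)C(=O)N1[C@@H](Cc2ccccc2)COC1=O | intermediate
8 | (4S)-4-benzyl-3-[(2S)-3-(3,3-dimethyloxiran-2-yl)-2-(prop-1-en-2-yl)propanoyl]oxazolidin-2-one (both epimers at the oxirane carbon) | C=C(C)[C@H](CC1OC1(C)C)C(=O)N1[C@@H](Cc2ccccc2)COC1=O | intermediate
9 | (2S)-5-methyl-2-(prop-1-en-2-yl)hexane-1,5-diol | C=C(C)[C@H](CCC(C)(C)O)CO | intermediate
10 | (5S)-6-iodo-2-methyl-5-(prop-1-en-2-yl)hexan-2-ol | C=C(C)[C@H](CCC(C)(C)O)CI | intermediate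
11 | triethyl{[(5S)-6-iodo-2-methyl-5-(prop-1-en-2-yl)hexan-2-yl]oxy}silane | C=C(C)[C@H](CCC(C)(C)O[Si](CC)(CC)CC)CI | intermediate
12 | 4-bromo-3-methoxyphenol | COc1cc(O)ccc1Br | starting material
13 | (4-bromo-3-methoxyphenoxy)(tert-butyl)dimethylsilane | COc1cc(O[Si](C)(C)C(C)(C)C)ccc1Br | intermediate
14 | diallyl oxalate | C=CCOC(=O)C(=O)OCC=C | starting material
15 | [4-(tert-butyldimethylsilyloxy)-2-methoxyphenyl]lithium | COc1cc(O[Si](C)(C)C(C)(C)C)ccc1[Li] | intermediate (not isolated)
16 | allyl 2-[4-(tert-butyldimethylsilyloxy)-2-methoxyphenyl]-2-oxoacetate | C=CCOC(=O)C(=O)c1ccc(O[Si](C)(C)C(C)(C)C)cc1OC | intermediate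
17 | allyl (2S)-2-hydroxy-2-[4-(tert-butyldimethylsilyloxy)-2-methoxyphenyl]acetate | C=CCOC(=O)[C@@H](O)c1ccc(O[Si](C)(C)C(C)(C)C)cc1OC | intermediate
18 | phloroglucinol (benzene-1,3,5-triol) | Oc1cc(O)cc(O)c1 | starting material
19 | 3,5-bis(tert-butyldimethylsilyloxy)phenol | Oc1cc(O[Si](C)(C)C(C)(C)C)cc(O[Si](C)(C)C(C)(C)C)c1 | intermediate
20 | 2-bromo-3,5-bis(tert-butyldimethylsilyloxy)phenol | Oc1cc(O[Si](C)(C)C(C)(C)C)cc(O[Si](C)(C)C(C)(C)C)c1Br | intermediate
21 | allyl (2R)-2-[2-bromo-3,5-bis(tert-butyldimethylsilyloxy)phenoxy]-2-[4-(tert-butyldimethylsilyloxy)-2-methoxyphenyl]acetate | C=CCOC(=O)[C@H](Oc1cc(O[Si](C)(C)C(C)(C)C)cc(O[Si](C)(C)C(C)(C)C)c1Br)c1ccc(O[Si](C)(C)C(C)(C)C)cc1OC | intermediate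
22 | (2R)-2-[2-bromo-3,5-bis(tert-butyldimethylsilyloxy)phenoxy]-2-[4-(tert-butyldimethylsilyloxy)-2-methoxyphenyl]acetic acid | OC(=O)[C@H](Oc1cc(O[Si](C)(C)C(C)(C)C)cc(O[Si](C)(C)C(C)(C)C)c1Br)c1ccc(O[Si](C)(C)C(C)(C)C)cc1OC | intermediate
23 | mixed anhydride of 22 with isobutyl hydrogen carbonate | CC(C)COC(=O)OC(=O)[C@H](Oc1cc(O[Si](C)(C)C(C)(C)C)cc(O[Si](C)(C)C(C)(C)C)c1Br)c1ccc(O[Si](C)(C)C(C)(C)C)cc1OC | intermediate (not isolated)
24 | (1R)-1-[2-bromo-3,5-bis(tert-butyldimethylsilyloxy)phenoxy]-3-diazo-1-[4-(tert-butyldimethylsilyloxy)-2-methoxyphenyl]propan-2-one | [N-]=[N+]=CC(=O)[C@H](Oc1cc(O[Si](C)(C)C(C)(C)C)cc(O[Si](C)(C)C(C)(C)C)c1Br)c1ccc(O[Si](C)(C)C(C)(C)C)cc1OC | intermediate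
25 | (3S)-3-[2-bromo-3,5-bis(tert-butyldimethylsilyloxy)phenoxy]-3-[4-(tert-butyldimethylsilyloxy)-2-methoxyphenyl]prop-1-en-1-one (ketene) | O=C=C[C@H](Oc1cc(O[Si](C)(C)C(C)(C)C)cc(O[Si](C)(C)C(C)(C)C)c1Br)c1ccc(O[Si](C)(C)C(C)(C)C)cc1OC | intermediate (not isolated)
26 | (2S)-8-bromo-5,7-bis(tert-butyldimethylsilyloxy)-2-[4-(tert-butyldimethylsilyloxy)-2-methoxyphenyl]chroman-4-one | CC(C)(C)[Si](C)(C)Oc1cc(O[Si](C)(C)C(C)(C)C)c2c(c1Br)O[C@H](c1ccc(O[Si](C)(C)C(C)(C)C)cc1OC)CC2=O | intermediate
27 | [(2S)-5-methyl-2-(prop-1-en-2-yl)-5-(triethylsilyloxy)hexyl]zinc iodide | C=C(C)[C@H](CCC(C)(C)O[Si](CC)(CC)CC)C[Zn]I | intermediate (not isolated)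
28 | (2S)-5,7-bis(tert-butyldimethylsilyloxy)-2-[4-(tert-butyldimethylsilyloxy)-2-methoxyphenyl]-8-[(2R)-5-methyl-2-(prop-1-en-2-yl)-5-(triethylsilyloxy)hexyl]chroman-4-one | C=C(C)[C@H](CCC(C)(C)O[Si](CC)(CC)CC)Cc1c(O[Si](C)(C)C(C)(C)C)cc(O[Si](C)(C)C(C)(C)C)c2c1O[C@H](c1ccc(O[Si](C)(C)C(C)(C)C)cc1OC)CC2=O | intermediate
29 | (2S)-5,7-dihydroxy-8-[(2R)-5-hydroxy-5-methyl-2-(prop-1-en-2-yl)hexyl]-2-(4-hydroxy-2-methoxyphenyl)chroman-4-one | C=C(C)[C@H](CCC(C)(C)O)Cc1c(O)cc(O)c2c1O[C@H](c1ccc(O)cc1OC)CC2=O | target

**Count.** Total: 17 steps. Longest linear sequence: 9 steps (7, 8, 9, 12, 13, 14, 15, 16, 17).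

**Steps most likely to fail**

Step 15. Ketene dimerisation, or ionisation of the benzylic C2–O1 bond in the Lewis-acid-activated ketene, may outrun C-acylation and cost material or configurational purity. The fallback sets out from 24 and makes the two bonds in two known operations. Wolff rearrangement in the presence of water (hν 450 nm, THF/H2O 10:1, rt) should give the homologated (3S)-3-[2-bromo-3,5-bis(tert-butyldimethylsilyloxy)phenoxy]-3-[4-(tert-butyldimethylsilyloxy)-2-methoxyphenyl]propanoic acid F1. Intramolecular Friedel–Crafts acylation of F1 through its mixed trifluoroacetic anhydride ((CF3CO)2O, CH2Cl2, 0 °C) would then close ring C and come back to the route at 26.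

Step 16. Reductive elimination at the di-ortho-substituted aryl–palladium centre may be slow, so that β-hydride elimination in the alkylpalladium species and protodebromination take over. The fallback sets out from 26 and 11 and forms the same bond by nickel-catalysed reductive cross-electrophile coupling of the bromide with the iodide itself (NiBr2(dme), 4,4'-di-tert-butyl-2,2'-bipyridine, Mn powder, DMA, rt). The alkyl partner then enters as a radical, and no organozinc reagent or alkylpalladium intermediate is involved. No compound outside the list is made (F0), and the route is rejoined at 28.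

Step 11. Site selectivity may be poor (attack at the carbon between the two silyloxy groups) and over-bromination may occur. The fallback sets out from 18 and reverses the order of events so that the regiochemistry is fixed by symmetry. Monobromination of phloroglucinol (NBS 1 equiv, THF, –78 °C) should give 2-bromobenzene-1,3,5-triol F2. Bis-silylation of F2 (TBSCl 2 equiv, imidazole, DMF, 0 °C) takes the unhindered hydroxyl para to bromine and one of the two equivalent ortho hydroxyls, and comes back to the route at 20.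

**Further compounds**

F1 | step 15 | (3S)-3-[2-bromo-3,5-bis(tert-butyldimethylsilyloxy)phenoxy]-3-[4-(tert-butyldimethylsilyloxy)-2-methoxyphenyl]propanoic acid | OC(=O)C[C@H](Oc1cc(O[Si](C)(C)C(C)(C)C)cc(O[Si](C)(C)C(C)(C)C)c1Br)c1ccc(O[Si](C)(C)C(C)(C)C)cc1OC
F0 | step 16 | none | none
F2 | step 11 | 2-bromobenzene-1,3,5-triol | Oc1cc(O)c(Br)c(O)c1
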